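One species is followed. Monday's run is this flask, and its reading at 150 min falls at the asked time, so I take 17.7% for now, with a scatter of 0.5 percentage points.

| flask | starting complex | incoming ligand | leaving ligand | protic impurity | temperature | remark | time |
|---|---|---|---|---|---|---|---|
| Monday's | 0.050 M | 0.20 M | 0.10 M | 5 mM | 35 °C | the very flask that is asked about, followed so far |  |
| Tuesday's | 0.050 M | 0.20 M | 0.10 M | 3.4 mM | 20 °C | run made earlier |  |
| flask | 0.050 M | 0.200 M | 0.100 M | 5.00 mM | 35 °C |  | 2.5 h |

| run | time / min | complex with one exchanged / % |
|---|---|---|
| Monday's | 8.00 | 37.0 |
| Monday's | 25.0 | 33.0 |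
| Monday's | 40.0 | 30.4 |
| Monday's | 60.0 | 25.5 |
| Monday's | 90.0 | 21.5 |
| Monday's | 120 | 18.4 |
| Monday's | 150 | 17.7 |
| Tuesday's | 0.833 | 6.2 |
| Tuesday's | 1.33 | 8.8 |
| Tuesday's | 2.00 | 12.0 |
| Tuesday's | 3.00 | 14.5 |
| Tuesday's | 5.00 | 20.3 |
| Tuesday's | 8.00 | 23.0 |
| Tuesday's | 12.0 | 24.4 |

(standard deviation of a reading: 0.5 percentage points)

- red: at 2.5 h add incoming ligand, 50.0% of the amount charged, then wait 5.0 h
- grey: at 2.5 h take out 90% of the leaving ligand then present, then wait 5.0 h
- violet: at 2.5 h raise the temperature by 15 K, then wait 5.0 h
- blue: change nothing and wait 5.0 h more

- complex with one exchanged, in percent of the starting complex first charged, at 2.5 h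
- which option adds most complex with one exchanged ("none" when 2 percentage points or less is all one gets) (red / grey / violet / blue / none)
- complex with one exchanged present, in percent of the starting complex first charged, after red
- complex with one exchanged present, in percent of the starting complex first charged, after violet

- additions bring no volume worth counting
- what was read earlier has a scatter of 0.5 percentage points, one standard deviation
- steps under discussion: starting complex + incoming ligand <-> leaving ligand + complex with one exchanged; complex with one exchanged + incoming ligand <-> leaving ligand + complex with two exchanged; complex with two exchanged + incoming ligand <-> leaving ligand + complex with three exchanged; complex with three exchanged + incoming ligand <-> leaving ligand + complex with four exchanged; protic impurity + incoming ligand -> quenched reagent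

But the reading does not show the ligands. Each exchange spends one incoming ligand and frees one leaving ligand. So let n be the exchanges per charged complex, and let r be the leaving ligand over the incoming ligand, the ligand part of each step's reaction quotient. The top is the leaving ligand charged plus n times the complex charged. The bottom is the incoming ligand charged, less the protic impurity, which I count as spent, less the same n times the complex.

At Monday's first reading I try n = 1, which gives r = 1.03. But the reading has since dropped to half of that value, so I go round again with n = 2 and get 2.11. I carry this ligand ratio at the asked time.

Red takes r to 1.03 and grey to 0.211, both lower than now. So I expect each to push this complex onward and cost it. Violet I read from the runs: Tuesday's last reading, 24.4%, stands against Monday's first, 37.0%, a factor of 1.52. The two runs lie as far apart in temperature as violet's rise, but their reading times differ, and Tuesday's run held 3.4 mM of protic impurity against 5 mM on Monday. So the factor is rough. On the present reading it gives an estimate of 26.8%, a gain of 9.1 points, so I commit to violet.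

The forecast gives 17.6% now, 12.5% after red, 13.5% after violet, and best none: “Nothing beats the present value, so best is none.”

The flask gives 18.0% now, 7.68% after red and 23.3% after violet. Best is violet, with 5.3 points gained, against −3 points for blue.

    starting complex + incoming ligand ⇌ leaving ligand + complex with one exchanged (K = 1.80, k = 1.16 /M/min, Ea = 56.0 kJ/mol, ΔH = −27.0 kJ/mol)
    complex with one exchanged + incoming ligand ⇌ leaving ligand + complex with two exchanged (K = 0.701, k = 2.14 /M/min, Ea = 44.0 kJ/mol, ΔH = −65.0 kJ/mol)
    complex with two exchanged + incoming ligand ⇌ leaving ligand + complex with three exchanged (K = 17.6, k = 0.376 /M/min, Ea = 59.0 kJ/mol, ΔH = −50.0 kJ/mol)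
    complex with three exchanged + incoming ligand ⇌ leaving ligand + complex with four exchanged (K = 3.70, k = 1.24 /M/min, Ea = 45.0 kJ/mol, ΔH = −5.00 kJ/mol)
    protic impurity + incoming ligand → quenched reagent (k = 19.1 /M/min, Ea = 50.0 kJ/mol)
    (constants at 35 °C)

The forecast and I part on violet, and my estimate of 26.8% stands above the flask's 23.3%. At the asked time this flask holds r = 2.41, against my 2.11. The neighbour charged with 0.25 M of leaving ligand gets the same reckoning at n = 2: r = 3.68, higher than this flask's. Its contents give 3.06, and at 150 min it holds 20.5% of the complex with one exchanged, more than this flask's 18.0%.

(All runs are simulated for substances that don't exist.)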